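The easy step is to count reagent: a double product holds two per substrate and a tris adduct holds 3.

in all of them: substrate 0.10 M

| run | reagent | remark | time |
|---|---|---|---|
| north-east | 0.13 M | run made earlier |  |
| south | 0.21 M | run made earlier |  |
| Thursday's | 0.150 M |  | 50 min |
| Sunday's | 0.200 M |  | 50 min |
| Tuesday's | 0.250 M |  | 50 min |

| run | time / min | tris adduct / % | double product / % |
|---|---|---|---|
| north-east | 8.00 | 5 | 39 |
| north-east | 20.0 | 8 | 41 |
| north-east | 25.0 | 7 | 42 |
| north-east | 40.0 | 5 | 40 |
| south | 8.00 | 22 | 67 |
| south | 20.0 | 22 | 66 |
| south | 25.0 | 23 | 66 |
| south | 40.0 | 23 | 66 |

(each reading ± 2 percentage points)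

- a reading or a percentage of double product counts all its forms, free or not

* final tris adduct, as a percentage of the substrate charged, for each flask in turn (Thursday's, Sunday's, Tuesday's)

Both earlier runs stand flat from 8.00 min to 40.0 min within the scatter, so I look for the end state in one number. Tuesday's flask has 2.50, and this uptake number, reagent charged per substrate charged, is the equivalents of the trade. It says how many reagents each substrate ends up holding on average, if the reagent charge has gone into products. The south run tests this. Its uptake number is 2.10, its mean readings of 66.3% double product and 22.5% tris adduct account for 2.00, and the gap of 0.100 faces an unread 11.2% of the charge. I read that remainder as a single product holding one reagent.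

In fractions of the charge, then, once the reagent is taken up, the uptake number equals single product plus twice double product plus 3 times tris adduct. A charge that is wholly double product and tris adduct has tris adduct equal to the uptake number minus two, so for Tuesday's flask I commit to 50.0%.

One number is not enough for the south run. The same subtraction gives it 10.0%, but its mean reading is 22.5%, more than the subtraction gives, beside the unread remainder. For Thursday's and Sunday's flasks I therefore draw a line between the run means, with 6.25% at 1.30, and get 10.3% and 20.5%.

The forecast gives 10%, 20% and 40%, and for Tuesday's flask, where I differ, it says “I take about 40%, with wide uncertainty”.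

The flasks give 9.15%, 19.9% and 46.3%.

    reagent + single product → double product (k = 0.960 M⁻¹ s⁻¹)
    crystals ⇌ double product, rate k2*(cs2 - [double product]) while solid is left; crystals form when [double product] > cs2 (solubility = 1.40 mM, k = 0.0450 s⁻¹)
    substrate + reagent → single product (k = 0.970 M⁻¹ s⁻¹)
    reagent + double product → tris adduct (k = 0.370 M⁻¹ s⁻¹)

Tuesday's flask still holds 1.49% of its reagent charge at 50.0 min, and at 500 min it stands at 0% reagent and 50.0% tris adduct, its uptake number of 2.50 minus two. Sunday's flask has an uptake number of 2.00 and reagent at 0%, and its 12.4% single product, 64.0% double product (crystals counted in) and 19.9% tris adduct at 50.0 min sum by the same count to 2.00.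

(The numbers in the tables are simulated on assumed constants; the scatter is artificial.)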